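A ratio, the gas deliverable against the starting material charged, told me where this flask would stand.

    starting material + dissolved gas ⇌ target (K1 = 8.0 M⁻¹, k1 = 0.14 M⁻¹ s⁻¹)
    gas phase ⇌ dissolved gas, rate k2*(csat - [dissolved gas]) (k2 = 0.0022 s⁻¹, csat = 120 mM)
    dissolved gas + target → over-reacted product (k3 = 0.061 M⁻¹ s⁻¹)
    dissolved gas + target → over-reaction product (k4 = 0.0011 M⁻¹ s⁻¹)

starting material 3.0 M; gas phase 120 mM (held); time 3.0 h

- at the start none of the gas is dissolved
- run time (flask): 3.0 h

* the target standing at 3.0 h, as a percentage of the starting material charged
* the change that raises the amount of target at 3.0 h, in percent of the starting material charged most ("none" if none brings more than 2 percentage points) (delta / theta / none)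
* amount of target at 3.0 h, in percent of the starting material charged, after delta

- delta: doubling the saturation concentration of gas phase, all else as stated
- theta: doubling the transfer coefficient of step 2, all else as stated

For whoever takes the bench next: this flask began with 3.0 M of starting material and no dissolved gas, and I reckoned what you would find at 3.0 h. I carried the delivery ratio, 0.950: the gas the transfer step can bring by that time into an empty solution, over the starting material charged. Each finished over-reaction took two gas, so I expected about 1.57 M of starting material left.

Balancing transfer against that consumption put [target] at the square root of equilibrium constant times [starting material] times delivery rate, over twice the summed over-reaction constants. That gave 0.164 M, or 5.45 %, with [dissolved gas] near 0.0130 M, below saturation, so I took transfer as the rate-limiting step.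

In this reckoning the root follows the ratio times one minus half the ratio, which peaks at a ratio of 1, the crossing, and this flask stood beside it. So I told you to leave saturation and transfer coefficient alone: doubling either took the ratio to 1.90, past the crossing, and my figure fell to 2.37 %.

The forecast gave 5.2 %, 3.6 % after delta, and none as the choice: “Neither change helps, so best is none.” We differed on both numbers.

The flask gave 5.20 %, 3.26 % after delta, and none as the choice. Delta brought −1.9 percentage points and theta −1.4 points; that choice would fail on a gain above 2 points. With 1.8 M of starting material in the same flask, the ratio was 1.58, past the crossing, so I reckoned 20.8 % of its starting material left and 4.43 % as target; that flask stood at 29.0 % and 4.66 %.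

(The rate constants are those of an exercise.)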